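**Plan**
- Cuts: the flavanone C2–aryl bond (to a chromone and an arylboronic acid), the aryl C6–B bond (to a C–H bond), and, in the dimethylchromanone fused to ring B, the C2–C3 and C4–C4a bonds together (to catechol acetonide and a terminal ynamide).
- Enabling feature: the chromanone oxygen O1 (on C8a) and the free hydroxyl on C8 are ortho neighbours on ring B, and C2 with its two methyl groups sits on O1 as a ketal-type carbon. O1, the C8 oxygen and C(CH3)2 are therefore stored as the dioxole ring of 2,2-dimethyl-1,3-benzodioxole; exchanging the C2–O(C8) bond for C2–C3 and acylating C4a gives the chromanone and frees the C8 hydroxyl.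
- Forward order: the pyranone ring on ring B is made first by a two-carbon ring expansion of the dioxole ring; C6 is then borylated; the preformed chromone (rings A and C) is joined by 1,4-addition; the three acetal groups are removed last.
- Stereochemistry: the only stereocentre (flavanone C2, S) is set by the chiral ligand in the rhodium-catalysed 1,4-addition; no later step is basic.

Key step: step 1

Assumption: in step 5 the (S)-configured biaryl bisphosphine is taken to deliver the aryl group to the chromone face that leads to the 2S product, by analogy with additions to cyclohex-2-enone; if the sense is the reverse, the (R)-ligand is used.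

**Step 1**
Reactants: 1 2,2-dimethyl-1,3-benzodioxole; 2 N-ethynyl-N,4-dimethylbenzenesulfonamide
Product: 4 8-hydroxy-2,2-dimethylchroman-4-one, via chromenyl sulfonamide silyl ether 3 (not isolated)
Conditions: TMSOTf (1.2 equiv), 2,6-di-tert-butyl-4-methylpyridine (1.3 equiv), 2 (1.5 equiv, added slowly), CH2Cl2, −20 °C to rt; then 2 M aq HCl, THF, 50 °C
Reagents that add atoms: water (O)
Why: Proposed new method: TMSOTf should silylate one ketal oxygen of 1 and heterolysis of that O–C(CH3)2 bond should give a 2-aryloxyprop-2-yl oxocarbenium ion with the neighbouring oxygen held as a silyl ether; the unsubstituted carbon of ynamide 2 adds to it (new CH–C(CH3)2 bond) to give an N-sulfonyl keteniminium ion, whose central carbon is attacked by the ring carbon ortho to the ether oxygen (new C–aryl bond), and proton loss to the hindered pyridine gives 3, which aqueous acid hydrolyses through an N-sulfonyliminium ion (enamide to ketone, silyl ether to phenol) to 4. The closest known reaction types are the Povarov-type [4+2] annulation of N-aryl iminium ions with ynamides, the oxa-Povarov annulation of aryl oxocarbenium ions with alkenes, Lewis-acid nucleophilic opening of catechol ketals and Friedel–Crafts capture of keteniminium ions. The pyranone ring closes by 6-exo-dig attack of the arene on the C=N bond of the keteniminium ion (the C=C bond stays in the ring), so the event is a stepwise cationic [4+2] that expands the five-membered dioxole ring by two carbons. No stereocentre is formed. The step needs regiocontrol (which oxygen keeps the C(CH3)2 carbon and which ortho carbon is acylated), which the mirror symmetry of 1 makes moot, and chemoselectivity for C-arylation over attack of the ether oxygen on the keteniminium carbon (oxete formation, carbonyl–ynamide metathesis), which the weakly basic aryl ether oxygen and the six-membered transition state to the activated ortho carbon should secure; the hindered base keeps the medium proton-free so that 2 is not lost to protonation and hydroarylation.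

**Step 2**
Reactants: 4 8-hydroxy-2,2-dimethylchroman-4-one
Product: 5 8-(methoxymethoxy)-2,2-dimethylchroman-4-one
Conditions: MOMCl (1.5 equiv), i-Pr2NEt (2 equiv), CH2Cl2, 0 °C to rt
Reagents that add atoms: chloromethyl methyl ether (COCCl)
Why: O-alkylation of the phenol with an α-chloro ether under amine base should be clean, since the ketone is not enolised by the amine.

**Step 3**
Reactants: 5 8-(methoxymethoxy)-2,2-dimethylchroman-4-one
Product: 7 [8-(methoxymethoxy)-2,2-dimethyl-4-oxochroman-6-yl]boronic acid, via pinacol boronate 6 (not isolated)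
Conditions: [Ir(OMe)(cod)]2 (1.5 mol %), 4,4'-di-tert-butyl-2,2'-bipyridine (3 mol %), B2pin2 (1.0 equiv), THF, 70 °C; then NaIO4, NH4OAc, acetone/H2O, rt
Reagents that add atoms: bis(pinacolato)diboron (CC1(C)OB(OC1(C)C)B1OC(C)(C)C(C)(C)O1); water (O)
Why: Iridium-catalysed aromatic C–H borylation is sterically controlled and C6 is the only ring C–H without an ortho substituent (C5 lies next to the acyl-bearing carbon, C7 next to the acetal oxygen); periodate then removes pinacol oxidatively to give the boronic acid.

**Step 4**
Reactants: 8 5,7-dihydroxy-4H-chromen-4-one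
Product: 9 5,7-bis(methoxymethoxy)-4H-chromen-4-one
Conditions: NaH (2.5 equiv), MOMCl (2.5 equiv), DMF, 0 °C to rt
Reagents that add atoms: chloromethyl methyl ether (COCCl)
Why: Double O-alkylation of the phenoxides; the non-nucleophilic hydride base is needed for the chelated C5 hydroxyl and does not open the pyranone ring.

**Step 5**
Reactants: 7 [8-(methoxymethoxy)-2,2-dimethyl-4-oxochroman-6-yl]boronic acid; 9 5,7-bis(methoxymethoxy)-4H-chromen-4-one
Product: 10 (2S)-5,7-bis(methoxymethoxy)-2-[8-(methoxymethoxy)-2,2-dimethyl-4-oxochroman-6-yl]chroman-4-one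
Conditions: [Rh(OH)((S)-MeO-F12-BIPHEP)]2 (1.5 mol %; ligand = 2,2'-bis[bis(3,4,5-trifluorophenyl)phosphino]-6,6'-dimethoxy-1,1'-biphenyl), 7 (1.5 equiv), toluene/H2O (10:1), 25–40 °C, no added base
Reagents that add atoms: none
Why: Hayashi–Miyaura asymmetric 1,4-addition of an arylboronic acid to a chromone (transmetalation, enantioface-selective insertion of the C2=C3 bond into the aryl–rhodium bond, protonolysis of the rhodium enolate by water), in which the chiral bisphosphine sets the C2 stereocentre and the base-free medium avoids reversible opening of the new pyranone ring.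

**Step 6**
Reactants: 10 (2S)-5,7-bis(methoxymethoxy)-2-[8-(methoxymethoxy)-2,2-dimethyl-4-oxochroman-6-yl]chroman-4-one
Product: 11 (2S)-5,7-dihydroxy-2-(8-hydroxy-2,2-dimethyl-4-oxochroman-6-yl)chroman-4-one
Conditions: 3 M HCl, MeOH/THF, 50 °C
Reagents that add atoms: none
Why: Acid-catalysed acetal cleavage removes all three methoxymethyl groups, and C2 should keep its configuration because ring opening of a flavanone needs base.

**Compound list**
1 | 2,2-dimethyl-1,3-benzodioxole | CC1(C)Oc2ccccc2O1 | starting material
2 | N-ethynyl-N,4-dimethylbenzenesulfonamide | C#CN(C)S(=O)(=O)c1ccc(C)cc1 | starting material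
3 | N,4-dimethyl-N-[2,2-dimethyl-8-(trimethylsilyloxy)-2H-chromen-4-yl]benzenesulfonamide | CC1(C)C=C(N(C)S(=O)(=O)c2ccc(C)cc2)c2cccc(O[Si](C)(C)C)c2O1 | intermediate
4 | 8-hydroxy-2,2-dimethylchroman-4-one | CC1(C)CC(=O)c2cccc(O)c2O1 | intermediate
5 | 8-(methoxymethoxy)-2,2-dimethylchroman-4-one | CC1(C)CC(=O)c2cccc(OCOC)c2O1 | intermediate
6 | 8-(methoxymethoxy)-2,2-dimethyl-6-(4,4,5,5-tetramethyl-1,3,2-dioxaborolan-2-yl)chroman-4-one | CC1(C)CC(=O)c2cc(B3OC(C)(C)C(C)(C)O3)cc(OCOC)c2O1 | intermediate
7 | [8-(methoxymethoxy)-2,2-dimethyl-4-oxochroman-6-yl]boronic acid | CC1(C)CC(=O)c2cc(B(O)O)cc(OCOC)c2O1 | intermediate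
8 | 5,7-dihydroxy-4H-chromen-4-one | O=c1ccoc2cc(O)cc(O)c12 | starting material
9 | 5,7-bis(methoxymethoxy)-4H-chromen-4-one | O=c1ccoc2cc(OCOC)cc(OCOC)c12 | intermediate
10 | (2S)-5,7-bis(methoxymethoxy)-2-[8-(methoxymethoxy)-2,2-dimethyl-4-oxochroman-6-yl]chroman-4-one | CC1(C)CC(=O)c2cc([C@@H]3CC(=O)c4c(OCOC)cc(OCOC)cc4O3)cc(OCOC)c2O1 | intermediate
11 | (2S)-5,7-dihydroxy-2-(8-hydroxy-2,2-dimethyl-4-oxochroman-6-yl)chroman-4-one | CC1(C)CC(=O)c2cc([C@@H]3CC(=O)c4c(O)cc(O)cc4O3)cc(O)c2O1 | target

**Step count**
Total steps: 6. Longest linear sequence: 5 steps (steps 1, 2, 3, 5, 6).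

**Steps most likely to fail**

1. Step 1 (proposed new method). The silyl triflate may ionise the diaryl ketal too little, the ynamide may be consumed by silylation or oligomerisation, or the keteniminium ion may be captured at oxygen instead of at the ring carbon. The fallback sets out from 1 and comes back at 4. Compound 1 is lithiated at C4 (n-BuLi, TMEDA, THF, −20 °C, ortho-metalation directed by the dioxole oxygen) and the aryllithium is acylated with N-methoxy-N,3-dimethylbut-2-enamide to give 1-(2,2-dimethyl-1,3-benzodioxol-4-yl)-3-methylbut-2-en-1-one F1. Heating with 2 M HCl in aqueous methanol at 60 °C should cleave the acetonide to 1-(2,3-dihydroxyphenyl)-3-methylbut-2-en-1-one F2. The hydroxyl ortho to the ketone then closes onto the enone by oxa-Michael addition, under the same conditions or on brief treatment with NaOAc in ethanol, to give 4.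

2. Step 5. Insertion into the electron-rich dioxygenated chromone may be slow, so that protodeboronation of 7 wins, and the enantiomeric purity may erode through reversible opening of the pyranone ring. The fallback sets out from 7 and 9 and comes back at 10. The two are joined under oxidative Heck-type conditions (Pd(OCOCF3)2, 1,10-phenanthroline, O2, DMF, 80 °C) to give the flavone 5,7-bis(methoxymethoxy)-2-[8-(methoxymethoxy)-2,2-dimethyl-4-oxochroman-6-yl]-4H-chromen-4-one F4. Asymmetric hydrogenation of its pyranone C2=C3 and C4=O bonds with a chiral ruthenium N-heterocyclic carbene catalyst (Ru(cod)(2-methylallyl)2, chiral imidazolinium salt, KOt-Bu, H2 under pressure, toluene) should give the cis-configured (2S,4S)-2-[4-hydroxy-8-(methoxymethoxy)-2,2-dimethylchroman-6-yl]-5,7-bis(methoxymethoxy)chroman-4-ol F5. The ring B ketone is expected to be reduced as well, as an inconsequential mixture of epimers. Oxidation of both carbinols with Dess–Martin periodinane in CH2Cl2 returns 10.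

3. Step 3. Borylation may compete at C5, directed by the ketone oxygen, and the ketone may be reduced by the boron hydride formed. The fallback sets out from 5 and comes back at 6. Compound 5 is iodinated with N-iodosuccinimide and catalytic CF3CO2H in MeCN at 0 °C. Substitution is expected at C6, para to the ring oxygen and meta to the ketone, because the two positions activated by the methoxymethoxy group (C5 and C7) are ortho and para to the deactivating acyl carbon; this gives 6-iodo-8-(methoxymethoxy)-2,2-dimethylchroman-4-one F3. Miyaura borylation (PdCl2(dppf), B2pin2, KOAc, dioxane, 80 °C) then gives pinacol boronate 6, which is cleaved to 7 as in step 3.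

**Further compounds**
F1 | step 1 | 1-(2,2-dimethyl-1,3-benzodioxol-4-yl)-3-methylbut-2-en-1-one | CC(C)=CC(=O)c1cccc2OC(C)(C)Oc12
F2 | step 1 | 1-(2,3-dihydroxyphenyl)-3-methylbut-2-en-1-one | CC(C)=CC(=O)c1cccc(O)c1O
F3 | step 3 | 6-iodo-8-(methoxymethoxy)-2,2-dimethylchroman-4-one | CC1(C)CC(=O)c2cc(I)cc(OCOC)c2O1
F4 | step 5 | 5,7-bis(methoxymethoxy)-2-[8-(methoxymethoxy)-2,2-dimethyl-4-oxochroman-6-yl]-4H-chromen-4-one | CC1(C)CC(=O)c2cc(-c3cc(=O)c4c(OCOC)cc(OCOC)cc4o3)cc(OCOC)c2O1
F5 | step 5 | (2S,4S)-2-[4-hydroxy-8-(methoxymethoxy)-2,2-dimethylchroman-6-yl]-5,7-bis(methoxymethoxy)chroman-4-ol | CC1(C)CC(O)c2cc([C@@H]3C[C@H](O)c4c(OCOC)cc(OCOC)cc4O3)cc(OCOC)c2O1
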